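The central cyclobutane (C5–C6–C6'–C5') carries two adjacent spiro-butenolide carbons (C5, C5') and two adjacent CHBr carbons (C6, C6'). It is therefore the head-to-head [2+2] dimer of a 4-bromo-5-(bromomethylene)butenolide. The core is C2-symmetric, but the two carbinol centres are opposite (S in one half, R in the other), so the target is a cross-dimer of enantiomeric monomers. One lipase resolution of the racemic monomer acetate delivers both halves and tags them as (S)-acetate and (R)-alcohol. Sensitised irradiation joins C6 to C6' and then closes the ring by C5–C5' recombination of a doubly stabilised 1,4-biradical, setting four stereocentres. The OH/OAc tag makes the two mirror-image cores diastereomeric and separable; acetylation erases it.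

Key step: step 8

Remark: fimbrolide numbering is used (O1, C2=O, C3, C4–Br, C5, exocyclic C6, carbinol C1'; primes mark the second half). In the target each C6–Br is trans to the O1 of its own half across the C5–C6 ring bond. Suprafacial addition to an (E)-bromomethylene group gives this relationship, so the E isomers formed in the flask are taken as the reacting species.

Step 1
Reactants: 1 ethyl acetoacetate; 2 ethyl 2-bromohexanoate
Product: 3 diethyl 2-acetyl-3-butylbutanedioate (mixture of diastereomers)
Conditions: NaOEt, EtOH, reflux
Reagents that add atoms: none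
Why: Acetoacetic ester alkylation, in which the stabilised sodium enolate of 1 displaces the activated secondary α-bromide of 2 (SN2); both new stereocentres are erased later, so their mixture does not matter.

Step 2
Reactants: 3 diethyl 2-acetyl-3-butylbutanedioate
Product: 4 2-butyl-4-oxopentanoic acid (racemic)
Conditions: 6 M aq. HCl, reflux
Reagents that add atoms: water O
Why: Acidic hydrolysis of both esters followed by ketonic decarboxylation of the β-keto acid (acetoacetic ester synthesis) leaves the γ-keto acid.

Step 3
Reactants: 4 2-butyl-4-oxopentanoic acid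
Product: 5 3,5-dibromo-2-butyl-4-oxopentanoic acid (mixture of diastereomers)
Conditions: Br2 (2 equiv), CHCl3, 0 °C to rt
Reagents that add atoms: bromine BrBr
Why: Acid-autocatalysed enol bromination of the ketone places one bromine on each α-carbon (C3 and C5), the usual pattern for levulinic acids in a non-hydroxylic solvent.

Step 4
Reactants: 5 3,5-dibromo-2-butyl-4-oxopentanoic acid
Product: 6 (5Z)-4-bromo-5-(bromomethylidene)-3-butylfuran-2(5H)-one
Conditions: conc. H2SO4, 105 °C, short contact time, then ice
Reagents that add atoms: none
Why: This is the established sulfuric acid cyclisation of brominated 2-alkyllevulinic acids, that is, enol-lactonisation and dehydration toward the CH2Br carbon with net dehydrogenation across C3–C4 at the expense of hot H2SO4; the Z alkene should form because C6–Br avoids C4–Br.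

Step 5
Reactants: 6 (5Z)-4-bromo-5-(bromomethylidene)-3-butylfuran-2(5H)-one
Product: 7 racemic (5Z)-4-bromo-3-(1-bromobutyl)-5-(bromomethylidene)furan-2(5H)-one
Conditions: NBS (1.05 equiv), (BzO)2 (cat.), PhCF3, reflux, visible lamp
Reagents that add atoms: N-bromosuccinimide O=C1CCC(=O)N1Br
Why: Wohl–Ziegler bromination takes the C1'–H, the only C–H whose radical is allylic to C3=C4 and conjugated with the dienolide; the new centre is racemic on purpose.

Step 6
Reactants: 7 racemic 1'-bromide
Product: 8 racemic 1-[(5Z)-4-bromo-5-(bromomethylidene)-2-oxo-2,5-dihydrofuran-3-yl]butyl acetate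
Conditions: NaOAc, AcOH, 100 °C
Reagents that add atoms: sodium acetate CC(=O)[O-].[Na+]
Why: Nucleophilic substitution of the activated allylic secondary bromide by acetate in buffered acetic acid, a medium too weakly basic to attack the vinylic bromides or the enol lactone.

Step 7
Reactants: 8 racemic acetate
Product: 9 (5Z)-4-bromo-5-(bromomethylidene)-3-[(1R)-1-hydroxybutyl]furan-2(5H)-one and 10 (1S)-1-[(5Z)-4-bromo-5-(bromomethylidene)-2-oxo-2,5-dihydrofuran-3-yl]butyl acetate (unreacted enantiomer, separated on silica)
Conditions: immobilised Burkholderia cepacia lipase, n-BuOH (3 equiv), MTBE, 30 °C, stopped at half conversion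
Reagents that add atoms: none
Why: Lipase-catalysed kinetic resolution by transesterification, where the empirical large/medium substituent model for secondary carbinols (large = furanone, medium = propyl) predicts deacylation of the (R)-acetate only; this sets C1' of both halves, (R) in 9 and (S) in the untouched 10.

Step 8
Reactants: 9 (R)-alcohol; 10 (S)-acetate
Product: 14 (1S)-1-[(5S,6S,11R,12R)-4,10,11,12-tetrabromo-9-[(1R)-1-hydroxybutyl]-2,8-dioxo-1,7-dioxadispiro[4.0.4.2]dodeca-3,9-dien-3-yl]butyl acetate, via E-alcohol 11 (not isolated), via E-acetate 12 (not isolated), via 1,4-biradical 13 (not isolated)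
Conditions: 9:10 = 1:1, 0.5 M each, thioxanthen-9-one (10 mol %), degassed CH2Cl2, 405 nm LED, −40 °C; chromatography on silica
Reagents that add atoms: none
Why: Triplet energy transfer from excited thioxanthen-9-one gives the C5=C6-twisted triplet of the dienolide, which first equilibrates 9 and 10 with their E isomers 11 and 12 and then bonds through C6 to C6' of a ground-state partner, because only this head-to-head union leaves both spins on C5 and C5', each a tertiary radical stabilised by O1 and by the C4=C3–C2=O unit (13). After intersystem crossing the four-membered ring closes by C5–C5' recombination of the 1,4-biradical, a stepwise [2+2] photocycloaddition whose closest known case is the head-to-head dimerisation of the γ-methylenebutenolide protoanemonin to the dispiro-cyclobutane anemonin. C5 and C5' are set in this closure with O1 and O1' on opposite ring faces, since the antiparallel arrangement of the two lactones cancels their dipoles and keeps C4–Br away from C4'–Br. C6 and C6' are set in the first bond formation as the trans-dibromide, which avoids eclipsed C–Br bonds, and the Br-trans-to-own-O1 relation copies the E geometry of 11 and 12 only if closure outruns C5–C6 rotation, for which the spin-orbit coupling of four bromine atoms (fast intersystem crossing), the low temperature and the high concentration are relied on. The substrate secures reaction at the exocyclic alkene and head-to-head orientation (the tetrasubstituted C3=C4 is shielded and only C6–C6' bonding gives the doubly stabilised biradical), whereas the remote carbinol centres induce neither cross-pairing nor one sense of core chirality, so pairing is statistical and 14 is separated on silica, the OH/OAc tag making homo-dimers, cross-dimers and the two cores of the cross-dimer chromatographically distinct, and assigned by X-ray analysis (anomalous dispersion of bromine). The product has lost the dienolide chromophore, is transparent at 405 nm and has a triplet above that of the sensitiser, which should shut off cycloreversion.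

Step 9
Reactants: 14 cross-dimer monoacetate
Product: 15 target, (1S)-1-[(5S,6S,11R,12R)-9-[(1R)-1-acetyloxybutyl]-4,10,11,12-tetrabromo-2,8-dioxo-1,7-dioxadispiro[4.0.4.2]dodeca-3,9-dien-3-yl]butyl acetate
Conditions: Ac2O, pyridine, CH2Cl2, 0 °C to rt
Reagents that add atoms: acetic anhydride CC(=O)OC(C)=O
Why: Pyridine-mediated O-acetylation of the one remaining secondary alcohol touches no stereocentre and removes the tag, giving the diacetate as the single enantiomer.

Compound list
1 | ethyl acetoacetate | CCOC(=O)CC(C)=O | starting material
2 | ethyl 2-bromohexanoate | CCCCC(Br)C(=O)OCC | starting material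
3 | diethyl 2-acetyl-3-butylbutanedioate | CCCCC(C(=O)OCC)C(C(C)=O)C(=O)OCC | intermediate
4 | 2-butyl-4-oxopentanoic acid | CCCCC(CC(C)=O)C(=O)O | intermediate
5 | 3,5-dibromo-2-butyl-4-oxopentanoic acid | CCCCC(C(Br)C(=O)CBr)C(=O)O | intermediate
6 | (5Z)-4-bromo-5-(bromomethylidene)-3-butylfuran-2(5H)-one | CCCCC1=C(Br)/C(=C/Br)OC1=O | intermediate
7 | racemic (5Z)-4-bromo-3-(1-bromobutyl)-5-(bromomethylidene)furan-2(5H)-one | CCCC(Br)C1=C(Br)/C(=C/Br)OC1=O | intermediate
8 | racemic 1-[(5Z)-4-bromo-5-(bromomethylidene)-2-oxo-2,5-dihydrofuran-3-yl]butyl acetate | CCCC(OC(C)=O)C1=C(Br)/C(=C/Br)OC1=O | intermediate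
9 | (5Z)-4-bromo-5-(bromomethylidene)-3-[(1R)-1-hydroxybutyl]furan-2(5H)-one | CCC[C@@H](O)C1=C(Br)/C(=C/Br)OC1=O | intermediate
10 | (1S)-1-[(5Z)-4-bromo-5-(bromomethylidene)-2-oxo-2,5-dihydrofuran-3-yl]butyl acetate | CCC[C@H](OC(C)=O)C1=C(Br)/C(=C/Br)OC1=O | intermediate
11 | (5E) isomer of alcohol 9 (1'R) | CCC[C@@H](O)C1=C(Br)/C(=C\Br)OC1=O | intermediate
12 | (5E) isomer of acetate 10 (1'S) | CCC[C@H](OC(C)=O)C1=C(Br)/C(=C\Br)OC1=O | intermediate
13 | 1,4-biradical: C6–C6' bonded (6R,6'R)-dibromide, radical centres at C5 and C5', (S)-acetate half and (R)-alcohol half | CCC[C@H](OC(C)=O)C1=C(Br)[C]([C@@H](Br)[C@H](Br)[C]2OC(=O)C([C@@H](CCC)O)=C2Br)OC1=O | intermediate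
14 | cross-dimer monoacetate, (5S,6S,11R,12R) core, (1S)-acetate and (1R)-alcohol side chains | CCC[C@H](OC(C)=O)C1=C(Br)[C@@]2(OC1=O)[C@@H](Br)[C@H](Br)[C@@]21OC(=O)C([C@@H](CCC)O)=C1Br | intermediate
15 | target diacetate, (5S,6S,11R,12R) core, (1S)- and (1R)-1-acetoxybutyl side chains | CCC[C@H](OC(C)=O)C1=C(Br)[C@@]2(OC1=O)[C@@H](Br)[C@H](Br)[C@@]21OC(=O)C([C@@H](CCC)OC(C)=O)=C1Br | target

Total step count: 9. Longest linear sequence: 9 steps (from 1 or 2 to 15).

Steps most likely to fail

Step 8. Several things may go wrong:
- Pairing of the two monomers is only statistical.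
- Rotation about C5–C6 in the biradical before closure would divert material to the less crowded isomers with Br syn to O1.
- A bromine atom may be lost from the biradical by β-scission.
- The remote carbinol centres give no facial bias.

Together these could leave 14 as a minor part of a complex mixture. The fallback sets out from 9 and comes back at 14. Alcohol 9 alone is irradiated under the same sensitisation, so only one pairing is possible and the head-to-head anti products are C2-symmetric. This cuts the number of isomers and eases their assignment, although the C5–C6 rotation risk remains. The C2-symmetric (R,R)-diol dimer with the (5S,6S,11R,12R) core F1 is separated from its core diastereomer. The opposite carbinol configuration is introduced afterwards by one Mitsunobu inversion (one equivalent each of PPh3, DIAD and AcOH, THF, 0 °C). The two hydroxyl groups of F1 are homotopic, so inversion at either one gives the same (S)-acetate/(R)-alcohol, which is 14.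

Step 7. The medium-sized propyl group may be discriminated incompletely, and the electrophilic bromofuranone may slowly alkylate and inactivate the enzyme. The fallback sets out from 7 and comes back at 9 and 10.
- Bromide 7 is hydrolysed in wet DMSO to the racemic alcohol F2.
- Dess–Martin periodinane oxidises it to the 3-butanoyl ketone F3.
- Corey–Bakshi–Shibata reduction with (S)-Me-CBS and catecholborane (toluene, −78 °C) should give 9.
- The same reduction with (R)-Me-CBS should give the (S)-alcohol F4, which Ac2O and pyridine convert into 10.

Step 4. Charring, over-bromination to the dibromomethylene series and loss of the C4 bromine may occur in hot oxidising acid. The fallback sets out from 2 and comes back at 6, and it installs C4–Br at the right oxidation level without an oxidising acid.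
- Ester 2 is quaternised with PPh3 to the phosphonium bromide F5, and aqueous NaOH gives the stabilised ylide F6.
- A Wittig reaction with methylketene, made in the flask from propanoyl chloride and Et3N, gives ethyl 2-butylpenta-2,3-dienoate F7.
- CuBr2 in aqueous acetone effects bromolactonisation of the 2,3-allenoate to 4-bromo-3-butyl-5-methylfuran-2(5H)-one F8.
- NBS under radical conditions brominates the doubly activated C5–H to the 5-bromide F9, and Et3N eliminates HBr to the 5-methylene butenolide F10.
- Br2 adds to the exocyclic alkene to give the tribromide F11, and DBU eliminates HBr to the thermodynamic Z alkene 6.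

Further compounds
F1 | step 8 | C2-symmetric (R,R)-diol dimer, (5S,6S,11R,12R) core | CCC[C@@H](O)C1=C(Br)[C@@]2(OC1=O)[C@@H](Br)[C@H](Br)[C@@]21OC(=O)C([C@@H](CCC)O)=C1Br
F2 | step 7 | racemic (5Z)-4-bromo-5-(bromomethylidene)-3-(1-hydroxybutyl)furan-2(5H)-one | CCCC(O)C1=C(Br)/C(=C/Br)OC1=O
F3 | step 7 | (5Z)-4-bromo-5-(bromomethylidene)-3-butanoylfuran-2(5H)-one | CCCC(=O)C1=C(Br)/C(=C/Br)OC1=O
F4 | step 7 | (5Z)-4-bromo-5-(bromomethylidene)-3-[(1S)-1-hydroxybutyl]furan-2(5H)-one | CCC[C@H](O)C1=C(Br)/C(=C/Br)OC1=O
F5 | step 4 | (1-ethoxy-1-oxohexan-2-yl)triphenylphosphonium bromide | CCCCC(C(=O)OCC)[P+](c1ccccc1)(c1ccccc1)c1ccccc1.[Br-]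
F6 | step 4 | ethyl 2-(triphenylphosphoranylidene)hexanoate | CCCCC(C(=O)OCC)=P(c1ccccc1)(c1ccccc1)c1ccccc1
F7 | step 4 | ethyl 2-butylpenta-2,3-dienoate (racemic) | CCCCC(=C=CC)C(=O)OCC
F8 | step 4 | 4-bromo-3-butyl-5-methylfuran-2(5H)-one (racemic) | CCCCC1=C(Br)C(C)OC1=O
F9 | step 4 | 4,5-dibromo-3-butyl-5-methylfuran-2(5H)-one (racemic) | CCCCC1=C(Br)C(C)(Br)OC1=O
F10 | step 4 | 4-bromo-3-butyl-5-methylidenefuran-2(5H)-one | CCCCC1=C(Br)C(=C)OC1=O
F11 | step 4 | 4,5-dibromo-5-(bromomethyl)-3-butylfuran-2(5H)-one (racemic) | CCCCC1=C(Br)C(Br)(CBr)OC1=O
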